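**Retrosynthetic overview**

1. The tetrahydrofuran of the target is the ring of a symmetric aromatic feedstock, dimethyl furan-3,4-dicarboxylate (1); no carbocycle or ether ring is built de novo.
2. Key disconnection, C2–aryl: an enantioselective 1,4-arylation of 1 with the arylzinc from bromide 2 breaks both the aromaticity and the C2v symmetry, giving dihydrofuran 3. This sets C2, then C3 by equilibration, and leaves one saturated ester and one vinylogous ester.
3. The saturated ester is reduced and lactonised onto the other ester (enol-ether lactone 4); alkene reduction gives the cis-fused lactone 5, where the ring fusion fixes C4.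
4. Last disconnection, aryl ketone C–C: the aryllithium from 4-bromoveratrole (6) opens lactone 5 to magnone B (7), releasing the CH2OH.
5. Ring order: furan (given) → 2,3-dihydrofuran → temporary γ-lactone fused on → tetrahydrofuran → lactone opened.

The target is (2S,3R,4R): aryl and CH2OH are 2,3-trans, CH2OH and aroyl are 3,4-cis.

Assumption: the BINAP antipode that delivers (2S)-3 must be found by a two-run screen; the route is drawn for that antipode.

**Route**

Step 1
Reactants: 1, dimethyl furan-3,4-dicarboxylate; 2, 5-bromo-1,2,3-trimethoxybenzene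
Product: 3, dimethyl (2S,3S)-2-(3,4,5-trimethoxyphenyl)-2,3-dihydrofuran-3,4-dicarboxylate (aryl and C3 ester trans; C4=C5 retained)
Conditions: 2, Mg, LiCl, THF, then ZnCl2 (ArZnCl, 2 equiv); 1, [RhCl(C2H4)2]2 (3 mol %), BINAP (6.5 mol %), TMSCl (2 equiv), THF, 20–40 °C; AcOH, −40 °C; then DBU (0.2 equiv), CH2Cl2, rt
Reagents that add atoms: none (the aryl group comes from 2; H at C3 from AcOH)
Why: Proposed new method: an aryl–Rh(I) species inserts one enantioface of the furan C2=C3 bond, which is the β,α-bond of a β-alkoxyacrylate, to give a Rh oxa-π-allyl that TMSCl traps as a silyl ketene acetal; this trapping masks the product against a second arylation and against E1cB opening, while syn-insertion leaves Rh anti to the only β-H so the arylfuran cannot re-form, and the cost of furan's small resonance energy (about 16 kcal/mol) is offset by the retained push–pull C4=C5 acrylate; the closest known reactions are Rh/BINAP asymmetric 1,4-addition of ArZnCl/TMSCl to 4-quinolones and 2,3-dihydro-4-pyridones and conjugate arylation of chromones; C2 is set by the catalyst, and C3 by DBU equilibration to the trans isomer (as in cis-to-trans epimerisation of 2-aryl-dihydrobenzofuran-3-carboxylates).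

Step 2
Reactants: 3, dimethyl (2S,3S)-2-(3,4,5-trimethoxyphenyl)-2,3-dihydrofuran-3,4-dicarboxylate
Product: 4, (3aR,4S)-4-(3,4,5-trimethoxyphenyl)-3a,4-dihydro-1H,3H-furo[3,4-c]furan-1-one (lactone C=O on the sp2 ring-fusion carbon; C6=C6a enol ether)
Conditions: LiBH4 (1.2 equiv), THF, 0 °C → rt; then CSA (10 mol %), PhMe, 70 °C (−MeOH)
Reagents that add atoms: none
Why: Chemoselective hydride reduction of the saturated C3 ester, because the C4 ester is a deactivated vinylogous carbonate, followed by acid-catalysed 5-exo lactonisation; C3 is no longer epimerisable from here on, and C2 is untouched.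

Step 3
Reactants: 4, (3aR,4S)-4-(3,4,5-trimethoxyphenyl)-3a,4-dihydro-1H,3H-furo[3,4-c]furan-1-one
Product: 5, (3aR,4S,6aR)-4-(3,4,5-trimethoxyphenyl)tetrahydro-1H,3H-furo[3,4-c]furan-1-one (cis-fused, aryl exo)
Conditions: H2 (1 atm), 5% Rh/Al2O3, EtOAc, rt
Reagents that add atoms: none
Why: Heterogeneous hydrogenation of the β-alkoxyacrylate alkene from the convex face gives the cis-fused bicyclo[3.3.0] lactone, which is also the only thermodynamically viable fusion (the new centre is α to the lactone C=O and would epimerise to cis); Rh on alumina is chosen to avoid benzylic C–O hydrogenolysis.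

Step 4
Reactants: 5, (3aR,4S,6aR)-4-(3,4,5-trimethoxyphenyl)tetrahydro-1H,3H-furo[3,4-c]furan-1-one; 6, 4-bromo-1,2-dimethoxybenzene
Product: 7, magnone B, (3,4-dimethoxyphenyl)[(3R,4R,5S)-4-(hydroxymethyl)-5-(3,4,5-trimethoxyphenyl)tetrahydrofuran-3-yl]methanone
Conditions: 6, n-BuLi, THF, −78 °C; then 5 (0.9 equiv), −78 °C; sat. NH4Cl at −78 °C
Reagents that add atoms: none (the aryl group comes from 6)
Why: Mono-addition of an aryllithium to a γ-lactone stops at the bicyclic lithium hemiketal, which on cold neutral quench opens to the aryl ketone and primary alcohol (as in furofuranone-to-lignan syntheses); the 3,4-cis relationship is inherited from the ring fusion and no stereocentre is touched.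

**Compound list**

1 | dimethyl furan-3,4-dicarboxylate | COC(=O)c1cocc1C(=O)OC | starting material
2 | 5-bromo-1,2,3-trimethoxybenzene | COc1cc(Br)cc(OC)c1OC | starting material
3 | dimethyl (2S,3S)-2-(3,4,5-trimethoxyphenyl)-2,3-dihydrofuran-3,4-dicarboxylate | COC(=O)C1=CO[C@H](c2cc(OC)c(OC)c(OC)c2)[C@H]1C(=O)OC | intermediate
4 | (3aR,4S)-4-(3,4,5-trimethoxyphenyl)-3a,4-dihydro-1H,3H-furo[3,4-c]furan-1-one | O=C1OC[C@@H]2[C@@H](c3cc(OC)c(OC)c(OC)c3)OC=C12 | intermediate
5 | (3aR,4S,6aR)-4-(3,4,5-trimethoxyphenyl)tetrahydro-1H,3H-furo[3,4-c]furan-1-one | O=C1OC[C@@H]2[C@@H](c3cc(OC)c(OC)c(OC)c3)OC[C@H]12 | intermediate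
6 | 4-bromo-1,2-dimethoxybenzene (4-bromoveratrole) | COc1ccc(Br)cc1OC | starting material
7 | magnone B | COc1ccc(C(=O)[C@H]2CO[C@H](c3cc(OC)c(OC)c(OC)c3)[C@H]2CO)cc1OC | target

**Totals**

Total steps: 4. Longest linear sequence: 4 (organometallics generated in situ). No protecting groups.

**Steps most likely to fail, with fallbacks**

1. Step 1. The furan may not insert, or the enolate may ring-open. Fallback: give up the arylmetal addition and make racemic 3 by Mn(OAc)3/Cu(OAc)2 oxidative [3+2] annulation of methyl 3,4,5-trimethoxycinnamate with methyl formylacetate. Then carry it through steps 2–3 and resolve lactone 5 (chiral SFC or lipase).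
2. Step 2. LiBH4 may also attack the vinylogous ester, or the lactone may not close. Fallback: differentiate the esters by hydrolysis instead of hydride. LiOH (1 equiv) cleaves only the saturated C3 ester, BH3·SMe2 reduces the resulting acid, and the hydroxy ester is then lactonised.
3. Step 4. Risks are double addition, enolisation of 5, or C4 epimerisation on work-up. Fallback: open 5 with MeNH(OMe)·HCl/AlMe3 to the Weinreb amide, protect the CH2OH as its TBS ether, add 3,4-dimethoxyphenylmagnesium bromide, and remove the silyl group with buffered TBAF.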